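**Retrosynthetic overview**
- The C6 methyl group goes on last: axial methylation of the six-membered peroxycarbenium ion from a 6-methoxy-1,2-dioxane fixes C6 relative to C3.
- The 1,2-dioxane is closed by 6-exo-tet opening of a trans-β-lactone by a C6 hydroperoxy ketal, which inverts C3 and frees the C1 carboxylate.
- The trans-β-lactone comes from a γ-keto aldehyde and propionyl bromide by catalytic asymmetric cyclocondensation, which sets C2 and C3.
- Key C4–C5 bond: the 1,4-keto aldehyde is made from the hypervalent-iodine enolonium of β-ionone (an umpoled enolate) and the enol silane of acetaldehyde; ring oxidation and chain hydrogenation then adjust the ionone part.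
- Ring order: the cyclohexene ring is bought with β-ionone, the β-lactone is formed first, and the 1,2-dioxane is formed last.

Assumption: the (S,S)-configured aluminium salen catalyst of step 3 is taken to give the (3R,4R)-lactone; if its sense is the opposite, the (R,R)-ligand is used.
Labels C1–C6 are those of the target's propanoate–dioxane chain (C1 ester carbon, C3 and C6 the two dioxane carbons).

Step 1
Reactants: 1 β-ionone [(E)-4-(2,6,6-trimethylcyclohex-1-en-1-yl)but-3-en-2-one]
Product: 2 (E)-trimethyl{[4-(2,6,6-trimethylcyclohex-1-en-1-yl)buta-1,3-dien-2-yl]oxy}silane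
Conditions: LiN(iPr)2 (1.05 equiv), THF, −78 °C; TMSCl; pentane, cold aq NaHCO3
Reagents that add atoms: chlorotrimethylsilane, C[Si](C)(C)Cl
Why: Kinetic deprotonation of the methyl group (the only α-CH of this dienone) and O-silylation of the cross-conjugated enolate give the terminal silyl enol ether regiospecifically (kinetic enol silane formation); no stereocenter is involved.

Step 2
Reactants: 2; 3 trimethyl(vinyloxy)silane
Product: 5 (E)-4-oxo-6-(2,6,6-trimethylcyclohex-1-en-1-yl)hex-5-enal, via enolonium species 4 (not isolated)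
Conditions: PhI(OH)OTs (1.05 equiv), BF3·OEt2 (1.5 equiv), CH2Cl2, −78 °C, 10 min; then 3 (3 equiv), −78 to −40 °C; cold aq NaHCO3
Reagents that add atoms: none
Why: Proposed new method: Koser's reagent with BF3 turns the enol silane into an O-bound hypervalent-iodine enolate whose former enolate carbon (C5) is now electrophilic, and the acetaldehyde enol silane attacks it with loss of PhI, so two natively nucleophilic α-carbons are joined to give the 1,4-keto aldehyde; the closest known reaction type is the two-stage hypervalent-iodine enolonium cross-coupling of a ketone silyl enol ether with a second silyl enol ether to give unsymmetrical 1,4-diketones, and no stereocenter is formed.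

Step 3
Reactants: 5; 6 propionyl bromide
Product: 7 (3R,4R)-3-methyl-4-[(4E)-3-oxo-5-(2,6,6-trimethylcyclohex-1-en-1-yl)pent-4-en-1-yl]oxetan-2-one
Conditions: 6 (3 equiv), iPr2NEt (2.5 equiv), [Al(L)Me]Br2 (10 mol%; L = dianion of (S,S)-N,N′-bis[5-tert-butyl-3-(pyridinium-1-ylmethyl)salicylidene]cyclohexane-1,2-diamine), CH2Cl2, −70 °C
Reagents that add atoms: none
Why: Catalytic asymmetric acyl halide–aldehyde cyclocondensation (formal ketene–aldehyde [2+2]): aluminium activates the aldehyde while the pyridinium arms hold the enolate from 6 as a contact ion pair, so an open anti-aldol transition state and ring closure give the trans-lactone and set C2 (R) and C3 (R at this stage) under catalyst control, with the dienone inert.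

Step 4
Reactants: 7
Product: 8 (3R,4R)-3-methyl-4-[(4E)-3-oxo-5-(2,6,6-trimethyl-3-oxocyclohex-1-en-1-yl)pent-4-en-1-yl]oxetan-2-one
Conditions: CrO3 (12 equiv), 3,5-dimethylpyrazole (12 equiv), CH2Cl2, −20 °C
Reagents that add atoms: chromium trioxide, O=[Cr](=O)=O
Why: Allylic oxidation with the CrO3–3,5-dimethylpyrazole complex at the only allylic ring methylene, as in the conversion of β-ionone to 4-oxo-β-ionone, leaves the lactone, the chain ketone and both stereocenters untouched.

Step 5
Reactants: 8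
Product: 9 (3R,4R)-3-methyl-4-[3-oxo-5-(2,6,6-trimethyl-3-oxocyclohex-1-en-1-yl)pentyl]oxetan-2-one
Conditions: H2 (1 atm), 5% Pd/C, EtOAc, rt, stopped after 1 equiv uptake
Reagents that add atoms: none
Why: Chemoselective heterogeneous hydrogenation reduces the disubstituted enone C=C while the hindered tetrasubstituted ring enone, both ketones and the β-lactone survive; the stereocenters are not touched.

Step 6
Reactants: 9
Product: 11 (3R,4R)-4-[3-hydroperoxy-3-methoxy-5-(2,6,6-trimethyl-3-oxocyclohex-1-en-1-yl)pentyl]-3-methyloxetan-2-one, via dimethyl ketal 10 (not isolated)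
Conditions: HC(OMe)3 (3 equiv), MeOH, PPTS (cat.), rt; then anhydrous H2O2 in Et2O (2 equiv), CSA (cat.), 0 °C; cold aqueous work-up, used crude
Reagents that add atoms: trimethyl orthoformate, COC(OC)OC; hydrogen peroxide, OO
Why: Acid-catalysed ketalisation of the only saturated ketone (the hindered conjugated ring ketone does not ketalise and a trans-3,4-dialkyl β-lactone tolerates weakly acidic methanol), followed by acid-catalysed exchange of one methoxy group for hydroperoxide through the oxocarbenium ion (ketal perhydrolysis); the peroxyketal carbon forms as a mixture that is erased in step 8.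

Step 7
Reactants: 11
Product: 13 methyl (2R)-2-{(3S)-6-methoxy-6-[2-(2,6,6-trimethyl-3-oxocyclohex-1-en-1-yl)ethyl]-1,2-dioxan-3-yl}propanoate, via caesium carboxylate 12 (not isolated)
Conditions: Cs2CO3 (1.5 equiv), DMF (0.01 M), 0 °C to rt; then MeI (3 equiv), 0 °C; aq NH4Cl
Reagents that add atoms: iodomethane, CI
Why: Proposed new method: the peroxide anion attacks the lactone β-carbon (C3) from the back in a strain-releasing 6-exo-tet SN2 with alkyl–oxygen cleavage, which inverts C3 to S, cannot proceed by E1cB (the lactone α-proton is not acidic to carbonate) and releases the C1 carboxylate that MeI then O-methylates; the closest known reaction types are alkyl–oxygen opening of β-lactones by azide, thiolate or halide with inversion and base-mediated 6-exo cyclisation of hydroperoxy ketals onto secondary sulfonates.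

Step 8
Reactants: 13
Product: 15 methyl diacarnoate A [methyl (2R)-2-{(3S,6R)-6-methyl-6-[2-(2,6,6-trimethyl-3-oxocyclohex-1-en-1-yl)ethyl]-1,2-dioxan-3-yl}propanoate], via peroxycarbenium ion 14 (not isolated)
Conditions: AlMe3 (3 equiv), TMSOTf (1.1 equiv), CH2Cl2, −78 °C; aq KNaC4H4O6 work-up
Reagents that add atoms: trimethylaluminium, C[Al](C)C
Why: Proposed new method: silylation of the more basic methoxy oxygen ionises the peroxyketal to the cyclic peroxycarbenium ion, and methyl is delivered along the axial trajectory of the half-chair that carries the C3 side chain pseudo-equatorially, so the methyl ends axial and cis to the C3 side chain (6R) whichever ketal epimer is used; the closest known reaction types are Lewis-acid substitution of 3-alkoxy-1,2-dioxanes by allylsilanes and silyl enol ethers through peroxycarbenium ions and axial C-methylation of cyclic ketals by AlMe3.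

**Compound list**
1 | β-ionone, (E)-4-(2,6,6-trimethylcyclohex-1-en-1-yl)but-3-en-2-one | CC(=O)/C=C/C1=C(C)CCCC1(C)C | starting material
2 | (E)-trimethyl{[4-(2,6,6-trimethylcyclohex-1-en-1-yl)buta-1,3-dien-2-yl]oxy}silane | C=C(O[Si](C)(C)C)/C=C/C1=C(C)CCCC1(C)C | intermediate
3 | trimethyl(vinyloxy)silane | C=CO[Si](C)(C)C | starting material
4 | enolonium species, the phenyl(tosyloxy)-λ3-iodanyl enol ether of β-ionone (not isolated) | C=C(O[I](c1ccccc1)OS(=O)(=O)c2ccc(C)cc2)/C=C/C3=C(C)CCCC3(C)C | intermediate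
5 | (E)-4-oxo-6-(2,6,6-trimethylcyclohex-1-en-1-yl)hex-5-enal | O=CCCC(=O)/C=C/C1=C(C)CCCC1(C)C | intermediate
6 | propionyl bromide | CCC(=O)Br | starting material
7 | (3R,4R)-3-methyl-4-[(4E)-3-oxo-5-(2,6,6-trimethylcyclohex-1-en-1-yl)pent-4-en-1-yl]oxetan-2-one | C[C@H]1C(=O)O[C@@H]1CCC(=O)/C=C/C2=C(C)CCCC2(C)C | intermediate
8 | (3R,4R)-3-methyl-4-[(4E)-3-oxo-5-(2,6,6-trimethyl-3-oxocyclohex-1-en-1-yl)pent-4-en-1-yl]oxetan-2-one | C[C@H]1C(=O)O[C@@H]1CCC(=O)/C=C/C2=C(C)C(=O)CCC2(C)C | intermediate
9 | (3R,4R)-3-methyl-4-[3-oxo-5-(2,6,6-trimethyl-3-oxocyclohex-1-en-1-yl)pentyl]oxetan-2-one | C[C@H]1C(=O)O[C@@H]1CCC(=O)CCC2=C(C)C(=O)CCC2(C)C | intermediate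
10 | (3R,4R)-4-[3,3-dimethoxy-5-(2,6,6-trimethyl-3-oxocyclohex-1-en-1-yl)pentyl]-3-methyloxetan-2-one (not isolated) | C[C@H]1C(=O)O[C@@H]1CCC(OC)(OC)CCC2=C(C)C(=O)CCC2(C)C | intermediate
11 | (3R,4R)-4-[3-hydroperoxy-3-methoxy-5-(2,6,6-trimethyl-3-oxocyclohex-1-en-1-yl)pentyl]-3-methyloxetan-2-one (both epimers at the peroxyketal carbon) | C[C@H]1C(=O)O[C@@H]1CCC(OC)(OO)CCC2=C(C)C(=O)CCC2(C)C | intermediate
12 | caesium (2R)-2-{(3S)-6-methoxy-6-[2-(2,6,6-trimethyl-3-oxocyclohex-1-en-1-yl)ethyl]-1,2-dioxan-3-yl}propanoate (not isolated) | [Cs+].[O-]C(=O)[C@H](C)[C@@H]1CCC(OC)(CCC2=C(C)C(=O)CCC2(C)C)OO1 | intermediate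
13 | methyl (2R)-2-{(3S)-6-methoxy-6-[2-(2,6,6-trimethyl-3-oxocyclohex-1-en-1-yl)ethyl]-1,2-dioxan-3-yl}propanoate (both C6 epimers) | COC(=O)[C@H](C)[C@@H]1CCC(OC)(CCC2=C(C)C(=O)CCC2(C)C)OO1 | intermediate
14 | (3S)-3-[(2R)-1-methoxy-1-oxopropan-2-yl]-6-[2-(2,6,6-trimethyl-3-oxocyclohex-1-en-1-yl)ethyl]-1,2-dioxan-6-ylium triflate, the peroxycarbenium ion (not isolated) | COC(=O)[C@H](C)[C@@H]1CCC(CCC2=C(C)C(=O)CCC2(C)C)=[O+]O1.[O-]S(=O)(=O)C(F)(F)F | intermediate
15 | methyl diacarnoate A, methyl (2R)-2-{(3S,6R)-6-methyl-6-[2-(2,6,6-trimethyl-3-oxocyclohex-1-en-1-yl)ethyl]-1,2-dioxan-3-yl}propanoate | COC(=O)[C@H](C)[C@@H]1CC[C@@](C)(CCC2=C(C)C(=O)CCC2(C)C)OO1 | target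

**Totals**
Total step count: 8. Longest linear sequence: 8 (fully linear from β-ionone). The enantiomeric purity of 15 is that of lactone 7.

**Three steps most likely to fail, with fallbacks**

Step 2 is the riskiest C–C bond formation. The aldehyde enol silane is a weaker nucleophile than the ketone enol silanes this coupling is known for. The dienyl enol ether may be over-oxidised or homocoupled. The 1,4-keto aldehyde can also cyclise to a furan under BF3. The fallback sets out from 1 and returns at 5: the kinetic lithium enolate of 1 (LiN(iPr)2, THF, −78 °C) is C-allylated with allyl bromide to give (E)-1-(2,6,6-trimethylcyclohex-1-en-1-yl)hepta-1,6-dien-3-one F1. Its terminal alkene alone is then cleaved by Lemieux–Johnson oxidation (OsO4 cat., NaIO4, 2,6-lutidine, dioxane–water) to give 5.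

Step 7 may fail through intermolecular attack of the peroxide anion on the lactone carbonyl, giving oligomeric peresters, or through slow substitution at the hindered secondary carbon. The fallback sets out from 9 and returns at 13. Compound 9 is treated with anhydrous ethereal H2O2 and catalytic H3PMo12O40, so that neutral H2O2 opens the lactone at C3 by alkyl–oxygen cleavage with inversion. The new hydroperoxide closes onto the C6 ketone to give (2R)-2-{(3S)-6-hydroxy-6-[2-(2,6,6-trimethyl-3-oxocyclohex-1-en-1-yl)ethyl]-1,2-dioxan-3-yl}propanoic acid F2. TMSCHN2 in MeOH–toluene gives its methyl ester, methyl (2R)-2-{(3S)-6-hydroxy-6-[2-(2,6,6-trimethyl-3-oxocyclohex-1-en-1-yl)ethyl]-1,2-dioxan-3-yl}propanoate F3. Exchange of the hemiketal hydroxyl for methoxy (MeOH, HC(OMe)3, PPTS) then gives 13.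

Step 8 may fail because AlMe3 can add to the ring ketone or attack the O–O bond, the ketal may ionise with ring opening, and the facial selectivity is unproven. The fallback sets out from 9 and returns at 15, giving up control at C6.
- The saturated ketone of 9 is methylenated with the Tebbe reagent Cp2Ti(μ-Cl)(μ-CH2)AlMe2 to give (3R,4R)-3-methyl-4-[3-methylidene-5-(2,6,6-trimethyl-3-oxocyclohex-1-en-1-yl)pentyl]oxetan-2-one F4.
- Mukaiyama–Isayama hydroperoxysilylation (Co(acac)2 cat., O2, Et3SiH, ClCH2CH2Cl) gives the tertiary triethylsilyl peroxide (3R,4R)-3-methyl-4-[3-methyl-3-(triethylsilylperoxy)-5-(2,6,6-trimethyl-3-oxocyclohex-1-en-1-yl)pentyl]oxetan-2-one F5 as both C6 epimers.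
- Bu4NF buffered with AcOH frees the hydroperoxide (3R,4R)-4-[3-hydroperoxy-3-methyl-5-(2,6,6-trimethyl-3-oxocyclohex-1-en-1-yl)pentyl]-3-methyloxetan-2-one F6.
- Cs2CO3 in dilute DMF closes the dioxane as in step 7 to give caesium (2R)-2-{(3S)-6-methyl-6-[2-(2,6,6-trimethyl-3-oxocyclohex-1-en-1-yl)ethyl]-1,2-dioxan-3-yl}propanoate F7.
- MeI then gives 15 together with its C6 epimer, methyl (2R)-2-{(3S,6S)-6-methyl-6-[2-(2,6,6-trimethyl-3-oxocyclohex-1-en-1-yl)ethyl]-1,2-dioxan-3-yl}propanoate F8, which is removed by HPLC.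

Further compounds
F1 | step 2 | (E)-1-(2,6,6-trimethylcyclohex-1-en-1-yl)hepta-1,6-dien-3-one | C=CCCC(=O)/C=C/C1=C(C)CCCC1(C)C
F2 | step 7 | (2R)-2-{(3S)-6-hydroxy-6-[2-(2,6,6-trimethyl-3-oxocyclohex-1-en-1-yl)ethyl]-1,2-dioxan-3-yl}propanoic acid | OC(=O)[C@H](C)[C@@H]1CCC(O)(CCC2=C(C)C(=O)CCC2(C)C)OO1
F3 | step 7 | methyl (2R)-2-{(3S)-6-hydroxy-6-[2-(2,6,6-trimethyl-3-oxocyclohex-1-en-1-yl)ethyl]-1,2-dioxan-3-yl}propanoate | COC(=O)[C@H](C)[C@@H]1CCC(O)(CCC2=C(C)C(=O)CCC2(C)C)OO1
F4 | step 8 | (3R,4R)-3-methyl-4-[3-methylidene-5-(2,6,6-trimethyl-3-oxocyclohex-1-en-1-yl)pentyl]oxetan-2-one | C[C@H]1C(=O)O[C@@H]1CCC(=C)CCC2=C(C)C(=O)CCC2(C)C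
F5 | step 8 | (3R,4R)-3-methyl-4-[3-methyl-3-(triethylsilylperoxy)-5-(2,6,6-trimethyl-3-oxocyclohex-1-en-1-yl)pentyl]oxetan-2-one | C[C@H]1C(=O)O[C@@H]1CCC(C)(OO[Si](CC)(CC)CC)CCC2=C(C)C(=O)CCC2(C)C
F6 | step 8 | (3R,4R)-4-[3-hydroperoxy-3-methyl-5-(2,6,6-trimethyl-3-oxocyclohex-1-en-1-yl)pentyl]-3-methyloxetan-2-one | C[C@H]1C(=O)O[C@@H]1CCC(C)(OO)CCC2=C(C)C(=O)CCC2(C)C
F7 | step 8 | caesium (2R)-2-{(3S)-6-methyl-6-[2-(2,6,6-trimethyl-3-oxocyclohex-1-en-1-yl)ethyl]-1,2-dioxan-3-yl}propanoate | [Cs+].[O-]C(=O)[C@H](C)[C@@H]1CCC(C)(CCC2=C(C)C(=O)CCC2(C)C)OO1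
F8 | step 8 | methyl (2R)-2-{(3S,6S)-6-methyl-6-[2-(2,6,6-trimethyl-3-oxocyclohex-1-en-1-yl)ethyl]-1,2-dioxan-3-yl}propanoate | COC(=O)[C@H](C)[C@@H]1CC[C@](C)(CCC2=C(C)C(=O)CCC2(C)C)OO1
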